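**Retrosynthetic overview**
1. The strategy rests on the seven-membered ring: C10 (the carbon bearing the exocyclic CH2), C9 (oxygen) and C8 (CH2) sit in a row between the methines C1 and C7. This is the carbon pattern of a 2-diazo-3-siloxybut-3-enoate laid across a C1=C5–C6=C7 diene whose C1=C5 bond is a cyclopentene.
2. Key disconnection: C1–C10 and C7–C8, by rhodium-carbenoid cyclopropanation of C1=C5 followed by divinylcyclopropane Cope shift. The five-membered ring comes intact from cyclopentenone; the seven-membered ring is the only ring formed.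
3. Diene 11 comes from a Negishi union of the zinc reagent of bromo ketal 4 with vinyl iodide 8 (C11 from the (S)-Roche ester); diazo ester 14 comes from methyl acetoacetate.
4. After the key step: C5=C6 hydroboration; ester to C10 methylene/C9 ketone; C6 ketone and ring-fusion equilibration; CBS reduction at C9; C9-hydroxyl-directed reduction at C6; C4 ketal to enol triflate to methyl.
5. Side chain last: C12 aldehyde, (Z)-alkoxyallylboration (C12, C13), acetylation, cross-metathesis to the isobutenyl group, PMB removal.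

Key step: step 9

Numbering and faces: C1 and C5 are the ring-fusion carbons (C1 next to C10), C2–C4 complete the five-membered ring (C4 bears the methyl), C6 is the carbinol, C7 bears the side chain, C8 is CH2, C9 bears the acetoxy group, and C11 (methyl), C12, C13, C14, C15 form the side chain. The seven-membered ring is viewed with C10→C9→C8→C7→C6→C5→C1 clockwise; β is towards the viewer. The target has H1 α, H5 β, 6-OH β, C7 side chain β, 9-OAc α, and (11R,12S,13S).

Assumption: Rh2(S-PTAD)4 is taken as the catalyst enantiomer that adds the carbenoid to the face of C1 leading to 16. The sense of induction for this ring alkene is not secure, and Rh2(R-PTAD)4 is the mirror-image choice if it proves opposite.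

Remark: the C5 and C6 configurations made in step 10 are provisional; both are reset in steps 12 and 14.

**Step 1**
Reactants: 1 cyclopent-2-en-1-one
Product: 3 2-bromocyclopent-2-en-1-one, via 2,3-dibromocyclopentanone 2 (not isolated)
Conditions: Br2, CH2Cl2, 0 °C; then Et3N, 0 °C → rt
Reagents that add atoms: bromine, BrBr
Why: Bromine addition to the enone and amine-induced loss of HBr from the α,β-dibromide (addition–elimination) should give the 2-bromoenone; no stereocenter is formed.

**Step 2**
Reactants: 3 2-bromocyclopent-2-en-1-one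
Product: 4 6-bromo-1,4-dioxaspiro[4.4]non-6-ene
Conditions: HOCH2CH2OH, p-TsOH·H2O (cat.), benzene, reflux, Dean–Stark
Reagents that add atoms: ethylene glycol, OCCO
Why: Acid-catalysed ketalisation with azeotropic removal of water masks the ketone so that the C–Br bond can later undergo halogen–lithium exchange; no stereocenter.

**Step 3**
Reactants: 5 methyl (S)-3-hydroxy-2-methylpropanoate
Product: 6 methyl (S)-3-(tert-butyldiphenylsilyloxy)-2-methylpropanoate
Conditions: TBDPSCl, imidazole, CH2Cl2, 0 °C → rt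
Reagents that add atoms: tert-butyl(chloro)diphenylsilane, CC(C)(C)[Si](Cl)(c1ccccc1)c1ccccc1
Why: Imidazole-promoted silylation of the primary alcohol installs a bulky silyl ether that should last to step 20 and screen the neighbouring C–H bonds in step 9; C11 is untouched.

**Step 4**
Reactants: 6 methyl (S)-3-(tert-butyldiphenylsilyloxy)-2-methylpropanoate
Product: 7 (S)-3-(tert-butyldiphenylsilyloxy)-2-methylpropanal
Conditions: i-Bu2AlH, CH2Cl2, −78 °C; aq. KNaC4H4O6
Reagents that add atoms: none
Why: Half-reduction of the ester through the tetrahedral aluminate, stable at −78 °C, should give the aldehyde without enolising the α-stereocenter.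

**Step 5**
Reactants: 7 (S)-3-(tert-butyldiphenylsilyloxy)-2-methylpropanal
Product: 8 tert-butyl{[(2R,3E)-4-iodo-2-methylbut-3-en-1-yl]oxy}diphenylsilane
Conditions: CrCl2, CHI3, THF/1,4-dioxane, 0 °C → rt
Reagents that add atoms: iodoform, IC(I)I
Why: Takai olefination: the gem-dichromium species from CHI3 adds to the aldehyde and eliminates to the E-vinyl iodide under non-basic conditions, so the allylic stereocenter (now R by priority change only) is kept.

**Step 6**
Reactants: 4 6-bromo-1,4-dioxaspiro[4.4]non-6-ene; 8 tert-butyl{[(2R,3E)-4-iodo-2-methylbut-3-en-1-yl]oxy}diphenylsilane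
Product: 11 tert-butyl{[(2R,3E)-4-(1,4-dioxaspiro[4.4]non-6-en-6-yl)-2-methylbut-3-en-1-yl]oxy}diphenylsilane, via alkenyllithium 9 (not isolated), via alkenylzinc chloride 10 (not isolated)
Conditions: 4, n-BuLi, THF, −78 °C; ZnCl2, −78 → 0 °C; then 8, Pd(PPh3)4 (5 mol %), rt
Reagents that add atoms: none
Why: Negishi coupling (bromine–lithium exchange, transmetalation to zinc, palladium-catalysed sp2–sp2 coupling) should join C5 to C6 with retention of the E geometry of 8; no new stereocenter.

**Step 7**
Reactants: 12 methyl acetoacetate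
Product: 13 methyl 2-diazo-3-oxobutanoate
Conditions: 4-AcNHC6H4SO2N3, Et3N, MeCN, 0 °C → rt
Reagents that add atoms: 4-acetamidobenzenesulfonyl azide, CC(=O)Nc1ccc(cc1)S(=O)(=O)N=[N+]=[N-]
Why: Regitz diazo transfer to the active methylene of the β-keto ester.

**Step 8**
Reactants: 13 methyl 2-diazo-3-oxobutanoate
Product: 14 methyl 3-(tert-butyldimethylsilyloxy)-2-diazobut-3-enoate
Conditions: TBSOTf, Et3N, CH2Cl2, 0 °C
Reagents that add atoms: tert-butyldimethylsilyl triflate, CC(C)(C)[Si](C)(C)OS(=O)(=O)C(F)(F)F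
Why: Soft enolisation and O-silylation of the methyl ketone should give the siloxyvinyl diazoacetate, which is used without storage.

**Step 9**
Reactants: 11 diene; 14 methyl 3-(tert-butyldimethylsilyloxy)-2-diazobut-3-enoate
Product: 16 (4+3) adduct with C10 ester and C9 silyl enol ether and C5=C6 alkene, via cis-dialkenylcyclopropane 15 (not isolated)
Conditions: Rh2(S-PTAD)4 {dirhodium tetrakis[(S)-(1-adamantyl)(N-phthalimido)acetate]} (2 mol %), 14 (3 equiv, slow addition), hexanes, −26 °C → rt; then PhMe, 80 °C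
Reagents that add atoms: none
Why: Rh2(S-PTAD)4 takes N2 from 14 and the resulting donor/acceptor rhodium carbenoid adds to the ring alkene, bonding C10 first to the unhindered C1 (charge building at C5, where it is allylic) and then to C5, to give cis-1,2-dialkenylcyclopropane 15; a boat-shaped [3,3] shift then forms C7–C8 and breaks the strained C5–C10 bond. The closest known reaction type is the tandem cyclopropanation/Cope rearrangement of siloxyvinyl diazoacetates with dienes (formal (4+3) cycloaddition). The seven-membered ring closes as a 3-atom (C10, C9, C8) plus 4-atom (C1, C5, C6, C7) union by sigmatropic ring expansion of the three-membered ring. C1 is set by the chiral carboxylate ligands, which choose the face of the ring alkene, and C7 is tied to C1 because the E geometry of C6=C7 is carried through the boat transition state (H1 and H7 cis). The step needs attack at C1=C5 and not at C6=C7 or at C–H bonds: E-1,2-disubstituted alkenes are poor partners for these bulky carbenoids, and the TBDPS group screens the C–H bonds next to oxygen. Warming at the end lets any cyclopropane with trans alkenyl groups equilibrate through reversible opening of the donor–acceptor C5–C10 bond and rearrange as well.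

**Step 10**
Reactants: 16 (4+3) adduct
Product: 18 6α-alcohol with H5 α, via C6 alkylborane 17 (not isolated)
Conditions: BH3·THF, THF, 0 °C → rt; then NaBO3·4H2O, THF/H2O, rt
Reagents that add atoms: sodium perborate tetrahydrate (active form Na[B(OH)3(OOH)]), [Na+].OO[B-](O)(O)O
Why: Hydroboration–oxidation of the only unhindered trisubstituted alkene should place boron at C6 and H at C5 by syn addition from the convex α face, with perborate chosen to spare the silyl enol ether; both new centres are provisional.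

**Step 11**
Reactants: 18 6α-alcohol
Product: 20 10-methylene-9-ketone with free 6α-hydroxyl, via enol silane diol 19 (not isolated)
Conditions: i-Bu2AlH, CH2Cl2, −78 → 0 °C; aq. KNaC4H4O6; then PPTS (cat.), CH2Cl2, 0 °C → rt
Reagents that add atoms: none
Why: Reduction of the vinylogous carbonate ester to the allylic alcohol and acid-triggered loss of that hydroxyl pushed by the enol silane (Stork–Danheiser-type transposition) should unveil the α-methylene ketone with the C4 ketal intact; no stereocenter is formed.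

**Step 12**
Reactants: 20 10-methylene-9-ketone
Product: 22 trans-fused 10-methylene-6,9-dione, via cis-fused dione 21 (not isolated)
Conditions: Dess–Martin periodinane, NaHCO3, CH2Cl2, rt; then DBU (0.3 equiv), PhMe, rt
Reagents that add atoms: none
Why: Dess–Martin oxidation gives the C6 ketone and base equilibration through the C6 enolate should turn C5 to the trans ring fusion (H5 β), the isomer in which C2, C4 and the C7 side chain are all equatorial on a twist-chair seven-membered ring; C7 can also enolise but already has the equatorial orientation.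

**Step 13**
Reactants: 22 trans-fused 10-methylene-6,9-dione
Product: 23 9α-hydroxy-10-methylene-6-ketone
Conditions: (S)-2-methyl-CBS-oxazaborolidine (0.5 equiv), catecholborane (1.2 equiv), PhMe, −78 °C
Reagents that add atoms: none
Why: Corey–Bakshi–Shibata reduction of the less hindered enone carbonyl, with the alkenyl flank as the large group and C8H2 as the small group, should give the (9R) α-alcohol by reagent control and leave the doubly α-branched C6 ketone.

**Step 14**
Reactants: 23 9α-hydroxy-10-methylene-6-ketone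
Product: 24 6β,9α-diol
Conditions: Me4NBH(OAc)3, MeCN/AcOH, −20 °C → rt
Reagents that add atoms: none
Why: Hydroxyl-directed reduction (Evans–Saksena type): the axial 9α-hydroxyl exchanges onto boron and should deliver hydride across the ring to the α face of C6, giving the 6β-alcohol, since this reagent does not reduce a ketone without such delivery.

**Step 15**
Reactants: 24 6β,9α-diol
Product: 25 9α-silyl ether with free 6β-hydroxyl
Conditions: TBSCl, imidazole, DMF, 0 °C → rt
Reagents that add atoms: tert-butyl(chloro)dimethylsilane, CC(C)(C)[Si](C)(C)Cl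
Why: Silylation should select the allylic C9 hydroxyl, because the C6 hydroxyl is flanked by two methine carbons.

**Step 16**
Reactants: 25 9α-silyl ether
Product: 26 6β-PMB ether
Conditions: NaH, 4-MeOC6H4CH2Br, n-Bu4NI (cat.), THF/DMF, 0 °C → rt
Reagents that add atoms: 4-methoxybenzyl bromide, COc1ccc(CBr)cc1
Why: Williamson etherification protects the C6 hydroxyl with a group that should survive fluoride, acid and base and is removed oxidatively at the end; the C9 silyl group is on the opposite face and cannot migrate.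

**Step 17**
Reactants: 26 6β-PMB ether
Product: 27 C4 ketone
Conditions: PPTS, acetone/H2O, 40 °C
Reagents that add atoms: water, O
Why: Mild acid hydrolysis of the dioxolane frees the C4 ketone; the reaction is stopped at conversion and worked up neutral so that C5 is not enolised.

**Step 18**
Reactants: 27 C4 ketone
Product: 29 C3=C4 enol triflate, via potassium enolate 28 (not isolated)
Conditions: KN(SiMe3)2, THF, −78 °C; then PhNTf2, −78 → 0 °C
Reagents that add atoms: N-phenylbis(trifluoromethanesulfonimide), FC(F)(F)S(=O)(=O)N(c1ccccc1)S(=O)(=O)C(F)(F)F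
Why: Kinetic deprotonation at the less hindered C3 methylene and O-triflation should fix the alkene at C3=C4 without touching the C5 methine.

**Step 19**
Reactants: 29 C3=C4 enol triflate
Product: 30 4-methyl C3=C4 alkene
Conditions: MeMgBr, Fe(acac)3 (5 mol %), THF/NMP, −30 → 0 °C
Reagents that add atoms: methylmagnesium bromide, C[Mg]Br
Why: Iron-catalysed Kumada-type cross-coupling of the alkenyl triflate should install the C4 methyl group; silyl and PMB ethers are inert.

**Step 20**
Reactants: 30 4-methyl C3=C4 alkene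
Product: 31 9α,12-diol
Conditions: n-Bu4NF, THF, rt
Reagents that add atoms: none
Why: Fluoride cleaves both silyl ethers (C9 and C12) while the PMB ether stays.

**Step 21**
Reactants: 31 9α,12-diol
Product: 32 C12 aldehyde
Conditions: TEMPO (cat.), PhI(OAc)2, CH2Cl2, rt
Reagents that add atoms: none
Why: Oxoammonium oxidation should take the primary alcohol in preference to the secondary allylic C9 hydroxyl, under non-basic conditions that keep C11.

**Step 22**
Reactants: 32 C12 aldehyde
Product: 34 (12S,13S)-12-hydroxy-13-(methoxymethoxy) compound with C14 vinyl, via O-borinate 33 (not isolated)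
Conditions: CH2=CHCH2OCH2OMe, sec-BuLi, THF, −78 °C; (+)-Ipc2BOMe; BF3·OEt2; then 32, −78 °C → rt; NaOH, H2O2
Reagents that add atoms: allyl methoxymethyl ether, C=CCOCOC
Why: Brown (Z)-γ-alkoxyallylboration: the chair transition state of the Z-allylborane gives the syn 12,13-dioxygen pattern, and the isopinocampheyl groups from (−)-α-pinene are expected to direct attack to the Re face of the aldehyde, setting (12S,13S) by reagent control (excess reagent covers the free C9 hydroxyl).

**Step 23**
Reactants: 34 (12S,13S)-12-hydroxy-13-(methoxymethoxy) compound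
Product: 35 9α,12,13-triol
Conditions: HCl (cat.), MeOH, 40 °C
Reagents that add atoms: none
Why: Acid-catalysed acetal exchange removes the methoxymethyl group while C13 still adjoins a terminal vinyl group, before the easily ionised isobutenyl carbinol exists.

**Step 24**
Reactants: 35 9α,12,13-triol
Product: 36 9,12,13-triacetate with C14 vinyl
Conditions: Ac2O, pyridine, DMAP (cat.), CH2Cl2, rt
Reagents that add atoms: acetic anhydride, CC(=O)OC(C)=O
Why: DMAP-catalysed acylation acetylates the three free hydroxyls; C6 is blocked as the PMB ether.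

**Step 25**
Reactants: 36 9,12,13-triacetate with C14 vinyl
Product: 37 9,12,13-triacetate with isobutenyl group
Conditions: second-generation Hoveyda–Grubbs catalyst RuCl2(H2IMes)(=CH-C6H4-2-O-i-Pr) (10 mol %), 2-methyl-2-butene, CH2Cl2, 40 °C
Reagents that add atoms: 2-methyl-2-butene, CC=C(C)C
Why: Olefin cross-metathesis should turn the monosubstituted vinyl group into the trisubstituted C14=C15 alkene, while the 1,1-disubstituted C10 methylene and the ring alkene are too hindered to take part.

**Step 26**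
Reactants: 37 9,12,13-triacetate with isobutenyl group
Product: 38 target
Conditions: DDQ, CH2Cl2/pH 7 buffer, 0 °C → rt
Reagents that add atoms: none
Why: Oxidative cleavage of the PMB ether (benzylic hydride abstraction, hydrolysis) frees the 6β-hydroxyl without touching acetates or alkenes.

**Compound list**
1 | cyclopent-2-en-1-one | O=C1C=CCC1 | starting material
2 | 2,3-dibromocyclopentan-1-one (trans, racemic) | O=C1CCC(Br)C1Br | intermediate (not isolated)
3 | 2-bromocyclopent-2-en-1-one | O=C1CCC=C1Br | intermediate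
4 | 6-bromo-1,4-dioxaspiro[4.4]non-6-ene | BrC1=CCCC12OCCO2 | intermediate
5 | methyl (S)-3-hydroxy-2-methylpropanoate | C[C@@H](CO)C(=O)OC | starting material
6 | methyl (S)-3-(tert-butyldiphenylsilyloxy)-2-methylpropanoate | C[C@@H](CO[Si](c1ccccc1)(c1ccccc1)C(C)(C)C)C(=O)OC | intermediate
7 | (S)-3-(tert-butyldiphenylsilyloxy)-2-methylpropanal | C[C@@H](CO[Si](c1ccccc1)(c1ccccc1)C(C)(C)C)C=O | intermediate
8 | tert-butyl{[(2R,3E)-4-iodo-2-methylbut-3-en-1-yl]oxy}diphenylsilane | C[C@@H](CO[Si](c1ccccc1)(c1ccccc1)C(C)(C)C)/C=C/I | intermediate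
9 | (1,4-dioxaspiro[4.4]non-6-en-6-yl)lithium | [Li]C1=CCCC12OCCO2 | intermediate (not isolated)
10 | chloro(1,4-dioxaspiro[4.4]non-6-en-6-yl)zinc | Cl[Zn]C1=CCCC12OCCO2 | intermediate (not isolated)
11 | tert-butyl{[(2R,3E)-4-(1,4-dioxaspiro[4.4]non-6-en-6-yl)-2-methylbut-3-en-1-yl]oxy}diphenylsilane (diene, key-step precursor) | CC(C)(C)[Si](c1ccccc1)(c1ccccc1)OC[C@H](C)/C=C/C1=CCCC12OCCO2 | intermediate
12 | methyl acetoacetate | CC(=O)CC(=O)OC | starting material
13 | methyl 2-diazo-3-oxobutanoate | CC(=O)C(=[N+]=[N-])C(=O)OC | intermediate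
14 | methyl 3-(tert-butyldimethylsilyloxy)-2-diazobut-3-enoate (key-step precursor) | C=C(O[Si](C)(C)C(C)(C)C)C(=[N+]=[N-])C(=O)OC | intermediate
15 | dialkenylcyclopropane: bicyclo[3.1.0]hexane (three-membered ring C1, C5, C10) with C4 ethylene ketal; C10 bears CO2Me and the 1-(TBS-oxy)vinyl group, C5 the E-alkenyl chain; both alkenyl groups and H1 on one face; (11R) | COC(=O)[C@]1(C(=C)O[Si](C)(C)C(C)(C)C)[C@@H]2CCC3(OCCO3)[C@]12/C=C/[C@@H](C)CO[Si](c1ccccc1)(c1ccccc1)C(C)(C)C | intermediate (not isolated)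
16 | (4+3) adduct: seven-membered ring C1–C10(CO2Me)=C9(OTBS)–C8H2–C7–C6H=C5, C4 ethylene ketal, C12 OTBDPS; H1 α, H7 α; (11R) | COC(=O)C1=C(O[Si](C)(C)C(C)(C)C)C[C@@H]([C@@H](C)CO[Si](c2ccccc2)(c2ccccc2)C(C)(C)C)C=C2C3(OCCO3)CC[C@@H]12 | intermediate (key-step product)
17 | C6 alkylborane of 16 (BH2 at C6 α, H5 α) | COC(=O)C1=C(O[Si](C)(C)C(C)(C)C)C[C@@H]([C@@H](C)CO[Si](c2ccccc2)(c2ccccc2)C(C)(C)C)[C@H](B)[C@H]2C3(OCCO3)CC[C@@H]12 | intermediate (not isolated)
18 | 6α-alcohol, H5 α (cis ring fusion), C10 ester and C9 silyl enol ether kept | COC(=O)C1=C(O[Si](C)(C)C(C)(C)C)C[C@@H]([C@@H](C)CO[Si](c2ccccc2)(c2ccccc2)C(C)(C)C)[C@H](O)[C@H]2C3(OCCO3)CC[C@@H]12 | intermediate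
19 | C10 hydroxymethyl enol silane, 6α-OH | OCC1=C(O[Si](C)(C)C(C)(C)C)C[C@@H]([C@@H](C)CO[Si](c2ccccc2)(c2ccccc2)C(C)(C)C)[C@H](O)[C@H]2C3(OCCO3)CC[C@@H]12 | intermediate (not isolated)
20 | 10-methylene-9-ketone, 6α-OH, cis-fused, C4 ketal | C=C1C(=O)C[C@@H]([C@@H](C)CO[Si](c2ccccc2)(c2ccccc2)C(C)(C)C)[C@H](O)[C@H]2C3(OCCO3)CC[C@@H]12 | intermediate
21 | 10-methylene-6,9-dione, cis-fused (H5 α) | C=C1C(=O)C[C@@H]([C@@H](C)CO[Si](c2ccccc2)(c2ccccc2)C(C)(C)C)C(=O)[C@H]2C3(OCCO3)CC[C@@H]12 | intermediate (not isolated)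
22 | 10-methylene-6,9-dione, trans-fused (H1 α, H5 β) | C=C1C(=O)C[C@@H]([C@@H](C)CO[Si](c2ccccc2)(c2ccccc2)C(C)(C)C)C(=O)[C@@H]2C3(OCCO3)CC[C@@H]12 | intermediate
23 | 9α-hydroxy-10-methylene-6-ketone, trans-fused | C=C1[C@H](O)C[C@@H]([C@@H](C)CO[Si](c2ccccc2)(c2ccccc2)C(C)(C)C)C(=O)[C@@H]2C3(OCCO3)CC[C@@H]12 | intermediate
24 | 6β,9α-diol | C=C1[C@H](O)C[C@@H]([C@@H](C)CO[Si](c2ccccc2)(c2ccccc2)C(C)(C)C)[C@@H](O)[C@@H]2C3(OCCO3)CC[C@@H]12 | intermediate
25 | 9α-OTBS, 6β-OH | C=C1[C@H](O[Si](C)(C)C(C)(C)C)C[C@@H]([C@@H](C)CO[Si](c2ccccc2)(c2ccccc2)C(C)(C)C)[C@@H](O)[C@@H]2C3(OCCO3)CC[C@@H]12 | intermediate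
26 | 9α-OTBS, 6β-OPMB, C4 ketal | C=C1[C@H](O[Si](C)(C)C(C)(C)C)C[C@@H]([C@@H](C)CO[Si](c2ccccc2)(c2ccccc2)C(C)(C)C)[C@@H](OCc2ccc(OC)cc2)[C@@H]2C3(OCCO3)CC[C@@H]12 | intermediate
27 | C4 ketone | C=C1[C@H](O[Si](C)(C)C(C)(C)C)C[C@@H]([C@@H](C)CO[Si](c2ccccc2)(c2ccccc2)C(C)(C)C)[C@@H](OCc2ccc(OC)cc2)[C@@H]2C(=O)CC[C@@H]12 | intermediate
28 | potassium C3=C4 enolate of 27 | C=C1[C@H](O[Si](C)(C)C(C)(C)C)C[C@@H]([C@@H](C)CO[Si](c2ccccc2)(c2ccccc2)C(C)(C)C)[C@@H](OCc2ccc(OC)cc2)[C@@H]2C([O-])=CC[C@@H]12.[K+] | intermediate (not isolated)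
29 | C3=C4 enol triflate | C=C1[C@H](O[Si](C)(C)C(C)(C)C)C[C@@H]([C@@H](C)CO[Si](c2ccccc2)(c2ccccc2)C(C)(C)C)[C@@H](OCc2ccc(OC)cc2)[C@@H]2C(OS(=O)(=O)C(F)(F)F)=CC[C@@H]12 | intermediate
30 | 4-methyl C3=C4 alkene; 9α-OTBS, 6β-OPMB, 12-OTBDPS | C=C1[C@H](O[Si](C)(C)C(C)(C)C)C[C@@H]([C@@H](C)CO[Si](c2ccccc2)(c2ccccc2)C(C)(C)C)[C@@H](OCc2ccc(OC)cc2)[C@@H]2C(C)=CC[C@@H]12 | intermediate
31 | 9α,12-diol, 6β-OPMB | C=C1[C@H](O)C[C@@H]([C@@H](C)CO)[C@@H](OCc2ccc(OC)cc2)[C@@H]2C(C)=CC[C@@H]12 | intermediate
32 | C12 aldehyde, 9α-OH, (11R) | C=C1[C@H](O)C[C@@H]([C@@H](C)C=O)[C@@H](OCc2ccc(OC)cc2)[C@@H]2C(C)=CC[C@@H]12 | intermediate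
33 | C12 O-diisopinocampheylborinate of 34 | C=C1[C@H](O)C[C@@H]([C@@H](C)[C@H](OB([C@H]4C[C@H]5C[C@@H]([C@@H]4C)C5(C)C)[C@H]4C[C@H]5C[C@@H]([C@@H]4C)C5(C)C)[C@H](C=C)OCOC)[C@@H](OCc2ccc(OC)cc2)[C@@H]2C(C)=CC[C@@H]12 | intermediate (not isolated)
34 | (11R,12S,13S) 12-hydroxy-13-(methoxymethoxy) compound with C14=CH2 | C=C1[C@H](O)C[C@@H]([C@@H](C)[C@H](O)[C@H](C=C)OCOC)[C@@H](OCc2ccc(OC)cc2)[C@@H]2C(C)=CC[C@@H]12 | intermediate
35 | 9α,12,13-triol | C=C1[C@H](O)C[C@@H]([C@@H](C)[C@H](O)[C@H](C=C)O)[C@@H](OCc2ccc(OC)cc2)[C@@H]2C(C)=CC[C@@H]12 | intermediate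
36 | 9,12,13-triacetate with C14 vinyl, 6β-OPMB | C=C1[C@H](OC(C)=O)C[C@@H]([C@@H](C)[C@H](OC(C)=O)[C@H](C=C)OC(C)=O)[C@@H](OCc2ccc(OC)cc2)[C@@H]2C(C)=CC[C@@H]12 | intermediate
37 | 9,12,13-triacetate with isobutenyl group, 6β-OPMB | C=C1[C@H](OC(C)=O)C[C@@H]([C@@H](C)[C@H](OC(C)=O)[C@H](C=C(C)C)OC(C)=O)[C@@H](OCc2ccc(OC)cc2)[C@@H]2C(C)=CC[C@@H]12 | intermediate
38 | CNP0194318.1 | C=C1[C@H](OC(C)=O)C[C@@H]([C@@H](C)[C@H](OC(C)=O)[C@H](C=C(C)C)OC(C)=O)[C@@H](O)[C@@H]2C(C)=CC[C@@H]12 | target

Total step count: 26. Longest linear sequence: 22 steps (steps 3–6 and 9–26).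

**Steps most likely to fail**

Step 9. The carbenoid may be lost to dimerisation, to C–H insertion or to attack at the wrong alkene before it reaches the trisubstituted ring alkene, and the face of addition at C1 may be poorly controlled. The fallback builds the same cyclopropane by ionic chemistry; it sets out from 11 and comes back at 16. The allylic ketal of 11 is hydrolysed (PPTS, wet acetone) to the cross-conjugated dienone F1. A Michael-initiated ring closure with methyl 2-chloroacetoacetate (K2CO3, DMF) gives the acetyl cyclopropane F2; a cinchona-derived primary amine as iminium catalyst can control the face, otherwise the C1 epimers are separated as diastereomers thanks to C11. TBSOTf/Et3N turns the acetyl group into the silyl enol ether F3, the C4-ketone analogue of 15. F3 undergoes the same Cope shift (rt to 80 °C) to the cycloheptadienone F4. Ketalisation with 1,2-bis(trimethylsilyloxy)ethane and catalytic TMSOTf at −78 °C returns 16.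

Step 12. The α-methylene ketone may be consumed by conjugate addition or dimerisation under base, or the ring-fusion equilibrium may be slow or incomplete. The fallback removes the enone before equilibration; it sets out from 20 and comes back at 23. CBS reduction of 20 gives the cis-fused diol F5, and the allylic C9 hydroxyl is silylated (TESCl, imidazole) to F6. Dess–Martin oxidation gives the cis-fused C6 ketone F7, which can be equilibrated with NaOMe/MeOH to the trans-fused ketone F8. HF·pyridine then removes the triethylsilyl group to give 23.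

Step 14. The C6 ketone may be masked as a transannular hemiketal with the C9 hydroxyl, or hydride may not be delivered across the ring, so that no reduction or the wrong face results. The fallback uses external delivery and then inversion; it sets out from 23 and comes back at 25. The C9 hydroxyl is silylated first (TBSCl, imidazole) to the ketone F9. LiBH(sec-Bu)3 should then attack from the more open β face to give the 6α-alcohol F10. Triflation (Tf2O, pyridine) gives F11, and displacement with n-Bu4NNO2 (Lattrell–Dax inversion, nitrite ester cleaved on work-up) gives the 6β-alcohol 25.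

**Further compounds**
F1 | step 9 | 2-[(1E,3R)-4-(tert-butyldiphenylsilyloxy)-3-methylbut-1-en-1-yl]cyclopent-2-en-1-one | O=C1CCC=C1/C=C/[C@@H](C)CO[Si](c1ccccc1)(c1ccccc1)C(C)(C)C
F2 | step 9 | acetyl cyclopropane: bicyclo[3.1.0]hexan-2-one with C10 bearing acetyl and CO2Me and C5 bearing the E-alkenyl chain | COC(=O)[C@]1(C(C)=O)[C@@H]2CCC(=O)[C@]12/C=C/[C@@H](C)CO[Si](c1ccccc1)(c1ccccc1)C(C)(C)C
F3 | step 9 | silyl enol ether of F2 (C4-ketone analogue of 15) | COC(=O)[C@]1(C(=C)O[Si](C)(C)C(C)(C)C)[C@@H]2CCC(=O)[C@]12/C=C/[C@@H](C)CO[Si](c1ccccc1)(c1ccccc1)C(C)(C)C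
F4 | step 9 | C4-ketone analogue of 16 | COC(=O)C1=C(O[Si](C)(C)C(C)(C)C)C[C@@H]([C@@H](C)CO[Si](c2ccccc2)(c2ccccc2)C(C)(C)C)C=C2C(=O)CC[C@@H]12
F5 | step 12 | cis-fused 6α,9α-diol with C10 methylene and C4 ketal | C=C1[C@H](O)C[C@@H]([C@@H](C)CO[Si](c2ccccc2)(c2ccccc2)C(C)(C)C)[C@H](O)[C@H]2C3(OCCO3)CC[C@@H]12
F6 | step 12 | 9α-triethylsilyl ether of F5 | C=C1[C@H](O[Si](CC)(CC)CC)C[C@@H]([C@@H](C)CO[Si](c2ccccc2)(c2ccccc2)C(C)(C)C)[C@H](O)[C@H]2C3(OCCO3)CC[C@@H]12
F7 | step 12 | cis-fused C6 ketone, 9α-OTES | C=C1[C@H](O[Si](CC)(CC)CC)C[C@@H]([C@@H](C)CO[Si](c2ccccc2)(c2ccccc2)C(C)(C)C)C(=O)[C@H]2C3(OCCO3)CC[C@@H]12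
F8 | step 12 | trans-fused C6 ketone, 9α-OTES | C=C1[C@H](O[Si](CC)(CC)CC)C[C@@H]([C@@H](C)CO[Si](c2ccccc2)(c2ccccc2)C(C)(C)C)C(=O)[C@@H]2C3(OCCO3)CC[C@@H]12
F9 | step 14 | trans-fused C6 ketone, 9α-OTBS | C=C1[C@H](O[Si](C)(C)C(C)(C)C)C[C@@H]([C@@H](C)CO[Si](c2ccccc2)(c2ccccc2)C(C)(C)C)C(=O)[C@@H]2C3(OCCO3)CC[C@@H]12
F10 | step 14 | 6α-alcohol, 9α-OTBS, trans-fused | C=C1[C@H](O[Si](C)(C)C(C)(C)C)C[C@@H]([C@@H](C)CO[Si](c2ccccc2)(c2ccccc2)C(C)(C)C)[C@H](O)[C@@H]2C3(OCCO3)CC[C@@H]12
F11 | step 14 | 6α-triflate of F10 | C=C1[C@H](O[Si](C)(C)C(C)(C)C)C[C@@H]([C@@H](C)CO[Si](c2ccccc2)(c2ccccc2)C(C)(C)C)[C@H](OS(=O)(=O)C(F)(F)F)[C@@H]2C3(OCCO3)CC[C@@H]12
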